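Atom numbers follow the elemane skeleton. Ring B is C5–C6–C7–C8–C9–C10, with CH3 and vinyl on C10, isopropenyl on C5, OH on C6, and the arm C11(OH)(C12H2OAc)(C13H2OAc) on C7.
Cuts, in retrosynthetic order: the two acetates; C11–C12 and C11–C13 (back to a C11 methyl ester, with C6 raised to a ketone); ring bond C7–C8; C6–C7 (malonate homologation); C5–C10 ([3,3] shift of an allyl ester).
Enabling feature: in ring B, C7 sits between the carbinol carbon C6 and the exocyclic C11. With C6 as ketone and C11 as ester carbon, C7 is a 1,3-dicarbonyl CH and the only soft nucleophile of the chain. Its ring bond to C8 lies opposite the crowded C5–C10 edge.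
Forward order: the C8–C9–C10–C1–C2 unit is built by carboalumination and joined to the acid as an ester. C5–C10 then forms by Ireland–Claisen rearrangement and C6–C7 by malonate acylation. Ring B, the only ring, closes by C7-to-C8 alkylation, and C12 and C13 are then added to C11.
Stereochemistry: C5 and C10 come from the chair transition state of a boron-enolate Ireland–Claisen rearrangement. The E-alkene and the enolate geometry set the relative configuration, and a C2-symmetric chiral diazaborolidine sets the absolute one. C7 is set by equilibration to the equatorial position, and C6 by dissolving-metal reduction to the equatorial alcohol.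
Key step: step 9

Assumption: the (R,R)-diazaborolidine is taken to deliver the (2S,3S)-acid of step 6, the configuration of the natural elemane series; if the sense of induction is the reverse, the equally accessible (S,S)-reagent is used and nothing else changes.

Step 1
Reactants: 1 but-3-yn-1-ol
Product: 2 tert-butyl(but-3-yn-1-yloxy)dimethylsilane
Conditions: TBSCl, imidazole, CH2Cl2, 0 °C to rt
Reagents that add atoms: tert-butyldimethylsilyl chloride, CC(C)(C)[Si](C)(C)Cl
Why: Routine imidazole-assisted silylation of a primary alcohol removes the acidic O–H before the organoaluminium step and marks the future C8 oxygen as different from the allylic oxygen made next.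

Step 2
Reactants: 2 tert-butyl(but-3-yn-1-yloxy)dimethylsilane
Product: 5 (E)-5-[(tert-butyldimethylsilyl)oxy]-3-methylpent-2-en-1-ol, via alkenyldimethylalane 3 (not isolated), via lithium alkenylalanate 4 (not isolated)
Conditions: Me3Al, Cp2ZrCl2 (cat.), CH2Cl2, 0 °C to rt; n-BuLi, THF/hexane, −30 °C; (CH2O)n, −30 °C to rt; H2O work-up
Reagents that add atoms: trimethylaluminium, C[Al](C)C; paraformaldehyde (as formaldehyde), C=O
Why: Negishi carboalumination adds CH3 and Al syn across the terminal alkyne with Al on the end carbon, and hydroxymethylation of the derived alanate proceeds with retention, so the trisubstituted alkene should arise as the E isomer.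

Step 3
Reactants: 5 (E)-5-[(tert-butyldimethylsilyl)oxy]-3-methylpent-2-en-1-ol; 6 3-methylbut-3-enoic acid
Product: 7 (E)-5-[(tert-butyldimethylsilyl)oxy]-3-methylpent-2-en-1-yl 3-methylbut-3-enoate
Conditions: DCC, DMAP (5 mol %), CH2Cl2, 0 °C
Reagents that add atoms: none
Why: Steglich esterification joins the primary allylic alcohol to the acid under near-neutral conditions, and the small DMAP loading at 0 °C is meant to keep the β,γ-double bond of the acyl part out of conjugation.

Step 4
Reactants: 7 (E)-5-[(tert-butyldimethylsilyl)oxy]-3-methylpent-2-en-1-yl 3-methylbut-3-enoate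
Product: 8 (E)-5-hydroxy-3-methylpent-2-en-1-yl 3-methylbut-3-enoate
Conditions: HF·pyridine, THF, 0 °C to rt
Reagents that add atoms: none
Why: Fluoride-driven cleavage of the Si–O bond under slightly acidic conditions frees the C8 alcohol without ester cleavage or alkene migration, and the E-alkene holds this hydroxyl too far from the ester for acyl transfer.

Step 5
Reactants: 8 (E)-5-hydroxy-3-methylpent-2-en-1-yl 3-methylbut-3-enoate
Product: 9 (E)-5-chloro-3-methylpent-2-en-1-yl 3-methylbut-3-enoate
Conditions: PPh3, N-chlorosuccinimide (premixed), THF, 0 °C to rt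
Reagents that add atoms: N-chlorosuccinimide, O=C1CCC(=O)N1Cl
Why: Appel-type chlorination (SN2 displacement of an alkoxyphosphonium ion by chloride) installs the C8 leaving group before any C6 carbonyl exists, which avoids the δ-lactone and cyclic hemiketal that a free C8 hydroxyl would form later, and a primary chloride is sluggish enough to pass through steps 6 and 7 untouched.

Step 6
Reactants: 9 (E)-5-chloro-3-methylpent-2-en-1-yl 3-methylbut-3-enoate
Product: 11 (2S,3S)-5-chloro-3-ethenyl-3-methyl-2-(prop-1-en-2-yl)pentanoic acid, via boron ketene acetal 10 (not isolated)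
Conditions: (R,R)-[ArSO2NHCH(Ph)]2 (Ar = 3,5-(CF3)2C6H3), BBr3, CH2Cl2, rt, then evaporation; 9, Et3N, toluene/hexane, −78 °C, then −20 to 4 °C; H2O work-up
Reagents that add atoms: none
Why: In this enantioselective boron-enolate Ireland–Claisen rearrangement, soft enolisation with Et3N in a non-polar medium gives the ketene acetal with the isopropenyl group trans to O–B, the chair transition state with the E-alkene places CH2CH2Cl equatorial and CH3 axial and so fixes the C5/C10 relative configuration, and the C2-symmetric diazaborolidine shields one enolate face and so fixes the absolute configuration.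

Step 7
Reactants: 11 (2S,3S)-5-chloro-3-ethenyl-3-methyl-2-(prop-1-en-2-yl)pentanoic acid; 12 potassium monomethyl malonate
Product: 14 methyl (4S,5S)-7-chloro-5-ethenyl-5-methyl-3-oxo-4-(prop-1-en-2-yl)heptanoate, via acyl imidazolide 13 (not isolated)
Conditions: 1,1'-carbonyldiimidazole, THF, rt; then 12, MgCl2, Et3N, MeCN (premixed), rt to 45 °C; dilute HCl work-up
Reagents that add atoms: none
Why: In the Masamune–Brooks homologation the acyl imidazolide C-acylates the magnesium enolate of the malonate half-ester with loss of CO2 under essentially neutral conditions, and the product is held as its magnesium chelate so that the sensitive allylic C5–H next to the new ketone is not exchanged.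

Step 8
Reactants: 14 methyl (4S,5S)-7-chloro-5-ethenyl-5-methyl-3-oxo-4-(prop-1-en-2-yl)heptanoate
Product: 15 methyl (4S,5S)-5-ethenyl-7-iodo-5-methyl-3-oxo-4-(prop-1-en-2-yl)heptanoate
Conditions: NaI, acetone, reflux
Reagents that add atoms: sodium iodide, [Na+].[I-]
Why: Finkelstein exchange, driven by precipitation of NaCl from acetone, turns the robust chloride into the soft and far better leaving group needed for ring closure under base-free conditions that leave the β-keto ester un-ionised.

Step 9
Reactants: 15 methyl (4S,5S)-5-ethenyl-7-iodo-5-methyl-3-oxo-4-(prop-1-en-2-yl)heptanoate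
Product: 17 methyl (1R,3S,4S)-4-ethenyl-4-methyl-2-oxo-3-(prop-1-en-2-yl)cyclohexane-1-carboxylate, via potassium enolate 16 (not isolated)
Conditions: K2CO3, acetone, 0.01 M, reflux; aq. NH4Cl work-up
Reagents that add atoms: none
Why: K2CO3 removes only the proton at C7, the carbon between the C6 ketone and the C11 ester, and the π lobe of C7 in the resulting chelated potassium enolate 16 displaces iodide from the primary carbon C8 in an intramolecular SN2 reaction that forms C7–C8. The closest known reaction type is the base-mediated cycloalkylation of ω-halo β-keto esters to 2-alkoxycarbonylcyclohexanones. Ring B closes in the 6-(enolendo)-exo-tet mode, the smallest enolendo ring size in which the enolate carbon can reach the rear of the C–I bond, and it closes at an unhindered CH2 two atoms away from the quaternary C10. The new stereocentre C7 stays acidic in the product and is therefore set by equilibration through the enolate: in the chair fixed by the equatorial isopropenyl group at C5 and the equatorial vinyl group at C10, the CO2Me group settles equatorial, which is the 1R configuration. The step needs C- over O-alkylation (attack through the C6 enolate oxygen would also close a six-membered ring) and cyclisation over dimerisation; the soft iodide, the tight potassium chelate in a weakly polar solvent, high dilution and the gem-disubstituted C10 in the tether all work in that direction. C5 is safe because the monoanion centred on C7 resists a second deprotonation at the allylic C5–H.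

Step 10
Reactants: 17 methyl (1R,3S,4S)-4-ethenyl-4-methyl-2-oxo-3-(prop-1-en-2-yl)cyclohexane-1-carboxylate
Product: 18 methyl (1R,2S,3S,4S)-4-ethenyl-2-hydroxy-4-methyl-3-(prop-1-en-2-yl)cyclohexane-1-carboxylate
Conditions: NaBH4, MeOH, −20 to 0 °C
Reagents that add atoms: none
Why: Borohydride reduction of the keto tautomer with the equatorial ester masks C6 and freezes C7, and because the axial C10 methyl group blocks the ring face syn to it, hydride should arrive from the opposite face and give the axial (2S) alcohol, a configuration that is erased in step 13 and therefore need not be clean.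

Step 11
Reactants: 19 benzyl chloromethyl ether
Product: 20 [(benzyloxy)methyl]tributylstannane
Conditions: Bu3SnH, LiN(iPr)2, THF, 0 °C; then 19, −78 °C to rt
Reagents that add atoms: tributylstannane, CCCC[SnH](CCCC)CCCC
Why: Deprotonation of Bu3SnH gives the stannyl anion, which displaces chloride from the chloromethyl ether in a plain SN2 reaction to give the storable precursor of a hydroxymethyl anion equivalent.

Step 12
Reactants: 18 methyl (1R,2S,3S,4S)-4-ethenyl-2-hydroxy-4-methyl-3-(prop-1-en-2-yl)cyclohexane-1-carboxylate; 20 [(benzyloxy)methyl]tributylstannane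
Product: 23 (1S,2S,3S,6R)-6-[1,3-bis(benzyloxy)-2-hydroxypropan-2-yl]-3-ethenyl-3-methyl-2-(prop-1-en-2-yl)cyclohexan-1-ol, via benzyloxymethyllithium 21 (not isolated), via monoadduct ketone alkoxide 22 (not isolated)
Conditions: 20 (5 equiv), n-BuLi (5 equiv), THF, −78 °C; then 18, −78 to −50 °C; H2O quench
Reagents that add atoms: none
Why: Tin–lithium exchange gives the α-alkoxy organolithium, whose first equivalent deprotonates the C6 hydroxyl (an alkoxide cannot be eliminated and it chelates and activates the ester) and whose next two equivalents add to C11 in the standard twofold organolithium addition to an ester, and no stereocentre arises because C11 carries two identical arms.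

Step 13
Reactants: 23 (1S,2S,3S,6R)-6-[1,3-bis(benzyloxy)-2-hydroxypropan-2-yl]-3-ethenyl-3-methyl-2-(prop-1-en-2-yl)cyclohexan-1-ol
Product: 24 (2S,3S,6S)-6-[1,3-bis(benzyloxy)-2-hydroxypropan-2-yl]-3-ethenyl-3-methyl-2-(prop-1-en-2-yl)cyclohexan-1-one
Conditions: Dess–Martin periodinane, NaHCO3, CH2Cl2, 0 °C to rt
Reagents that add atoms: none
Why: Dess–Martin oxidation acts on the only oxidisable hydroxyl, the strained axial C6 alcohol, leaves the tertiary C11 alcohol and both alkenes alone, and its buffered neutral medium avoids retro-aldol cleavage and epimerisation at C5 or C7.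

Step 14
Reactants: 24 (2S,3S,6S)-6-[1,3-bis(benzyloxy)-2-hydroxypropan-2-yl]-3-ethenyl-3-methyl-2-(prop-1-en-2-yl)cyclohexan-1-one
Product: 25 2-[(1R,2R,3S,4S)-4-ethenyl-2-hydroxy-4-methyl-3-(prop-1-en-2-yl)cyclohexyl]propane-1,2,3-triol
Conditions: Li, NH3(l)/THF, t-BuOH, −78 °C (24 added to the blue solution); then solid NH4Cl
Reagents that add atoms: none
Why: This dissolving-metal reduction does two jobs at once, since electron transfer to the C6 ketone gives a ketyl and then a carbanion that is protonated to the more stable equatorial (2R) alcohol trans to both neighbours, which hydride reagents cannot reach past the axial C10 methyl group, while the same electrons cleave both benzyl ethers and leave the unconjugated vinyl and isopropenyl groups alone.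

Step 15
Reactants: 25 2-[(1R,2R,3S,4S)-4-ethenyl-2-hydroxy-4-methyl-3-(prop-1-en-2-yl)cyclohexyl]propane-1,2,3-triol
Product: 26 2-[(1R,2R,3S,4S)-4-ethenyl-2-hydroxy-4-methyl-3-(prop-1-en-2-yl)cyclohexyl]-2-hydroxypropane-1,3-diyl diacetate (CNP0273389.1)
Conditions: Ac2O (2.2 equiv), pyridine, CH2Cl2, 0 °C
Reagents that add atoms: acetic anhydride, CC(=O)OC(C)=O
Why: This is selective acylation by steric differentiation, because without DMAP the two primary hydroxyls react far faster than the secondary C6 hydroxyl flanked by two branched ring carbons and than the tertiary C11 hydroxyl, so two equivalents of Ac2O should stop at the 12,13-diacetate.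

Compound list
1 | but-3-yn-1-ol | C#CCCO | starting material
2 | tert-butyl(but-3-yn-1-yloxy)dimethylsilane | C#CCCO[Si](C)(C)C(C)(C)C | intermediate
3 | (E)-[4-(tert-butyldimethylsilyloxy)-2-methylbut-1-en-1-yl]dimethylalane | C[Al](C)/C=C(\C)CCO[Si](C)(C)C(C)(C)C | intermediate
4 | lithium butyl[(E)-4-(tert-butyldimethylsilyloxy)-2-methylbut-1-en-1-yl]dimethylalanate | [Li+].CCCC[Al-](C)(C)/C=C(\C)CCO[Si](C)(C)C(C)(C)C | intermediate
5 | (E)-5-[(tert-butyldimethylsilyl)oxy]-3-methylpent-2-en-1-ol | OC/C=C(\C)CCO[Si](C)(C)C(C)(C)C | intermediate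
6 | 3-methylbut-3-enoic acid | C=C(C)CC(=O)O | starting material
7 | (E)-5-[(tert-butyldimethylsilyl)oxy]-3-methylpent-2-en-1-yl 3-methylbut-3-enoate | C=C(C)CC(=O)OC/C=C(\C)CCO[Si](C)(C)C(C)(C)C | intermediate
8 | (E)-5-hydroxy-3-methylpent-2-en-1-yl 3-methylbut-3-enoate | C=C(C)CC(=O)OC/C=C(\C)CCO | intermediate
9 | (E)-5-chloro-3-methylpent-2-en-1-yl 3-methylbut-3-enoate | C=C(C)CC(=O)OC/C=C(\C)CCCl | intermediate
10 | ketene acetal of 9 carrying the (4R,5R)-1,3-bis[3,5-bis(trifluoromethyl)phenylsulfonyl]-4,5-diphenyl-1,3,2-diazaborolidin-2-yl group on oxygen, isopropenyl cis to the allyloxy group | C=C(C)/C=C(\OC/C=C(\C)CCCl)OB1N(S(=O)(=O)c2cc(cc(c2)C(F)(F)F)C(F)(F)F)[C@H](c2ccccc2)[C@@H](c2ccccc2)N1S(=O)(=O)c3cc(cc(c3)C(F)(F)F)C(F)(F)F | intermediate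
11 | (2S,3S)-5-chloro-3-ethenyl-3-methyl-2-(prop-1-en-2-yl)pentanoic acid | C=C[C@](C)(CCCl)[C@H](C(=C)C)C(=O)O | intermediate
12 | potassium monomethyl malonate (potassium 3-methoxy-3-oxopropanoate) | COC(=O)CC(=O)[O-].[K+] | starting material
13 | (2S,3S)-5-chloro-3-ethenyl-1-(imidazol-1-yl)-3-methyl-2-(prop-1-en-2-yl)pentan-1-one | C=C[C@](C)(CCCl)[C@H](C(=C)C)C(=O)n1ccnc1 | intermediate
14 | methyl (4S,5S)-7-chloro-5-ethenyl-5-methyl-3-oxo-4-(prop-1-en-2-yl)heptanoate | C=C[C@](C)(CCCl)[C@H](C(=C)C)C(=O)CC(=O)OC | intermediate
15 | methyl (4S,5S)-5-ethenyl-7-iodo-5-methyl-3-oxo-4-(prop-1-en-2-yl)heptanoate | C=C[C@](C)(CCI)[C@H](C(=C)C)C(=O)CC(=O)OC | intermediate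
16 | potassium (Z)-enolate of 15 (C6–O− cis to CO2Me) | C=C[C@](C)(CCI)[C@H](C(=C)C)/C([O-])=C/C(=O)OC.[K+] | intermediate
17 | methyl (1R,3S,4S)-4-ethenyl-4-methyl-2-oxo-3-(prop-1-en-2-yl)cyclohexane-1-carboxylate | C=C[C@]1(C)CC[C@@H](C(=O)OC)C(=O)[C@H]1C(=C)C | intermediate
18 | methyl (1R,2S,3S,4S)-4-ethenyl-2-hydroxy-4-methyl-3-(prop-1-en-2-yl)cyclohexane-1-carboxylate | C=C[C@]1(C)CC[C@@H](C(=O)OC)[C@@H](O)[C@H]1C(=C)C | intermediate
19 | benzyl chloromethyl ether | ClCOCc1ccccc1 | starting material
20 | [(benzyloxy)methyl]tributylstannane | CCCC[Sn](CCCC)(CCCC)COCc1ccccc1 | intermediate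
21 | benzyloxymethyllithium | [Li]COCc1ccccc1 | intermediate
22 | lithium (1S,2S,3S,6R)-6-[(benzyloxy)acetyl]-3-ethenyl-3-methyl-2-(prop-1-en-2-yl)cyclohexan-1-olate | C=C[C@]1(C)CC[C@@H](C(=O)COCc2ccccc2)[C@@H]([O-])[C@H]1C(=C)C.[Li+] | intermediate
23 | (1S,2S,3S,6R)-6-[1,3-bis(benzyloxy)-2-hydroxypropan-2-yl]-3-ethenyl-3-methyl-2-(prop-1-en-2-yl)cyclohexan-1-ol | C=C[C@]1(C)CC[C@@H](C(O)(COCc2ccccc2)COCc2ccccc2)[C@@H](O)[C@H]1C(=C)C | intermediate
24 | (2S,3S,6S)-6-[1,3-bis(benzyloxy)-2-hydroxypropan-2-yl]-3-ethenyl-3-methyl-2-(prop-1-en-2-yl)cyclohexan-1-one | C=C[C@]1(C)CC[C@@H](C(O)(COCc2ccccc2)COCc2ccccc2)C(=O)[C@H]1C(=C)C | intermediate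
25 | 2-[(1R,2R,3S,4S)-4-ethenyl-2-hydroxy-4-methyl-3-(prop-1-en-2-yl)cyclohexyl]propane-1,2,3-triol | C=C[C@]1(C)CC[C@@H](C(O)(CO)CO)[C@H](O)[C@H]1C(=C)C | intermediate
26 | 2-[(1R,2R,3S,4S)-4-ethenyl-2-hydroxy-4-methyl-3-(prop-1-en-2-yl)cyclohexyl]-2-hydroxypropane-1,3-diyl diacetate | C=C[C@]1(C)CC[C@@H](C(O)(COC(C)=O)COC(C)=O)[C@H](O)[C@H]1C(=C)C | target

Total step count: 15. Longest linear sequence: 14 (steps 1–10 and 12–15; step 11 is a side branch).

Steps most likely to fail

Step 14. In the strongly basic medium the tertiary C11 alkoxide may fragment by retro-aldol cleavage before the ketone has taken up electrons. Enolisation towards C5 may scramble that centre or draw the isopropenyl double bond into conjugation, and long contact may start to saturate the vinyl group. The fallback separates the two tasks and reduces the ketone in a neutral, chelating medium. It sets out from 23, which has no ketone. Li in NH3 removes both benzyl groups to give the 6-epi tetraol F1, and selective acetylation as in step 15 gives the 6-epi diacetate F2. Dess–Martin oxidation then gives the keto diacetate F3. SmI2 in THF/MeOH binds the C11 hydroxyl and the ketone and reduces through a ketyl to the more stable equatorial alcohol. This comes back to the route at the target 26.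

Step 12. The basic organolithium may enolise the ester at C7, the sequence may stop after the first addition because of crowding around C11, or the reagent may decay by a [1,2]-shift on warming. The fallback reverses the polarity of the C7–C11 bond. It sets out from 17. Krapcho dealkoxycarbonylation (LiCl, wet DMSO, heat) gives the cyclohexanone F4. Kinetic deprotonation at the unbranched C7 with LiN(iPr)2 in THF at −78 °C is followed by aldol addition to commercial 1,3-bis(benzyloxy)propan-2-one, which brings in C11, C12 and C13 together. The reversible aldol places the bulky arm equatorial. This comes back to the route at 24, so that steps 10 to 13 fall away.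

Step 9. Ring closure through the enolate oxygen or intermolecular alkylation may compete with C-alkylation. The fallback forms C7–C8 between two molecules, where oxygen attack is no ring-closing shortcut, and closes ring B at C6–C7 instead. It sets out from 11. Trimethylsilyldiazomethane gives the chloro methyl ester F5. Alkylation of dimethyl malonate (NaH, NaI cat., DMF) gives the triester F6, and Krapcho dealkoxycarbonylation (LiCl, wet DMSO, heat) gives the heptanedioate F7. Dieckmann condensation (KOtBu, THF) is driven by formation of the stabilised enolate at C7 and comes back to the route at 17.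

Further compounds
F1 | step 14 | 2-[(1R,2S,3S,4S)-4-ethenyl-2-hydroxy-4-methyl-3-(prop-1-en-2-yl)cyclohexyl]propane-1,2,3-triol (6-epi tetraol) | C=C[C@]1(C)CC[C@@H](C(O)(CO)CO)[C@@H](O)[C@H]1C(=C)C
F2 | step 14 | 2-[(1R,2S,3S,4S)-4-ethenyl-2-hydroxy-4-methyl-3-(prop-1-en-2-yl)cyclohexyl]-2-hydroxypropane-1,3-diyl diacetate (6-epi diacetate) | C=C[C@]1(C)CC[C@@H](C(O)(COC(C)=O)COC(C)=O)[C@@H](O)[C@H]1C(=C)C
F3 | step 14 | 2-[(1S,3S,4S)-4-ethenyl-4-methyl-2-oxo-3-(prop-1-en-2-yl)cyclohexyl]-2-hydroxypropane-1,3-diyl diacetate (keto diacetate) | C=C[C@]1(C)CC[C@@H](C(O)(COC(C)=O)COC(C)=O)C(=O)[C@H]1C(=C)C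
F4 | step 12 | (2S,3S)-3-ethenyl-3-methyl-2-(prop-1-en-2-yl)cyclohexan-1-one | C=C[C@]1(C)CCCC(=O)[C@H]1C(=C)C
F5 | step 9 | methyl (2S,3S)-5-chloro-3-ethenyl-3-methyl-2-(prop-1-en-2-yl)pentanoate | C=C[C@](C)(CCCl)[C@H](C(=C)C)C(=O)OC
F6 | step 9 | dimethyl 2-[(3S,4S)-3-ethenyl-4-(methoxycarbonyl)-3,5-dimethylhex-5-en-1-yl]malonate | C=C[C@](C)(CCC(C(=O)OC)C(=O)OC)[C@H](C(=C)C)C(=O)OC
F7 | step 9 | dimethyl (2S,3S)-3-ethenyl-3-methyl-2-(prop-1-en-2-yl)heptanedioate | C=C[C@](C)(CCCC(=O)OC)[C@H](C(=C)C)C(=O)OC
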